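**Retrosynthetic overview**

- Locants: oxolane O1–C7 (ring B)–C8 (Me)–C8' (Me)–C7' (ring A); side chain C7'' (OH, ring C)–C8'' (Me, O–ring B).
- The plan rests on O1 lying between two benzylic carbons, C7 (ring B) and C7' (ring A): an ester of the ring B acid with the C7' carbinol already holds O1, C7, C7' and C8', so only the C7–C8 bond is missing.
- Disconnections, backwards: ring C–C7'' (chelation-controlled Grignard) and C8''–O (Mitsunobu on lactate); C8 methyl from a C8 vinyl group; C7–C8 by allylsilane attack on the C7 oxocarbenium ion made from the α-acetoxy ether of that ester.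
- The allylsilane comes from cross-metathesis, and the C7'–C8' bond from (Z)-crotylboration of O-benzylvanillin.
- Ring order: the three arenes are bought as vanillin-type units; the oxolane is the only ring made (step 6).

Key step: step 6

Remark: the minor (Z)-allylsilane from the cross-metathesis and both acetal epimers of the α-acetoxy ether are carried on unseparated, because both elements vanish in the cyclisation. Oxolanes are named with O1, C2 = C7, C3 = C8, C4 = C8', C5 = C7'.

**Route**

Step 1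
Reactants: 1 4-(benzyloxy)-3-methoxybenzaldehyde (O-benzylvanillin); 2 cis-2-butene
Product: 7 (1S,2R)-1-[4-(benzyloxy)-3-methoxyphenyl]-2-methylbut-3-en-1-ol, via (Z)-crotylpotassium 3 (not isolated), via potassium crotyl(methoxy)diisopinocampheylborate 4 (not isolated), via B-(Z)-crotyldiisopinocampheylborane 5 (not isolated), via diisopinocampheylborinate of the product 6 (not isolated)
Conditions: 2, KOt-Bu, n-BuLi, THF, −78 to −45 °C; (−)-B-methoxydiisopinocampheylborane [(−)-Ipc2BOMe, from (+)-α-pinene], −78 °C; BF3·OEt2; then 1, −78 °C; NaOH, H2O2, 0 °C to rt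
Reagents that add atoms: none
Why: Brown asymmetric crotylboration, in which the (Z)-crotylborane reacts through a chair Zimmerman–Traxler transition state so that the Z geometry gives the syn C7'/C8' pair, and the isopinocampheyl groups derived from (+)-α-pinene deliver the crotyl unit to the Si face of the aldehyde, setting C7' as S and C8' as R.

Step 2
Reactants: 7 (1S,2R)-1-[4-(benzyloxy)-3-methoxyphenyl]-2-methylbut-3-en-1-ol; 8 allyltrimethylsilane
Product: 9 (1S,2R,3E)-1-[4-(benzyloxy)-3-methoxyphenyl]-2-methyl-5-(trimethylsilyl)pent-3-en-1-ol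
Conditions: 8 (excess), second-generation Grubbs catalyst RuCl2(=CHPh)(PCy3)(H2IMes) (5 mol %), CH2Cl2, 40 °C
Reagents that add atoms: none
Why: Olefin cross-metathesis of the terminal alkene with an excess of the unhindered partner 8 releases ethene and should give mainly the (E)-allylsilane without touching C7' or C8'.

Step 3
Reactants: 10 vanillic acid
Product: 12 3-methoxy-4-[(triisopropylsilyl)oxy]benzoic acid, via bis-silylated vanillic acid 11 (not isolated)
Conditions: i-Pr3SiCl (2.3 equiv), imidazole, DMF, rt; then K2CO3, THF/MeOH/H2O, rt; citric acid work-up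
Reagents that add atoms: triisopropylsilyl chloride, CC(C)[Si](Cl)(C(C)C)C(C)C
Why: Silylation of both acidic sites followed by selective hydrolysis of the silyl ester, which is far more labile than the hindered aryl silyl ether (protecting-group chemistry).

Step 4
Reactants: 9 (1S,2R,3E)-1-[4-(benzyloxy)-3-methoxyphenyl]-2-methyl-5-(trimethylsilyl)pent-3-en-1-ol; 12 3-methoxy-4-[(triisopropylsilyl)oxy]benzoic acid
Product: 13 (1S,2R,3E)-1-[4-(benzyloxy)-3-methoxyphenyl]-2-methyl-5-(trimethylsilyl)pent-3-en-1-yl 3-methoxy-4-[(triisopropylsilyl)oxy]benzoate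
Conditions: DCC, DMAP (cat.), CH2Cl2, 0 °C to rt
Reagents that add atoms: none
Why: Steglich esterification joins O1 to C7 at the acid oxidation level with retention at C7', since the C7'–O bond is not broken.

Step 5
Reactants: 13 the ester of step 4
Product: 15 {[(1S,2R,3E)-1-[4-(benzyloxy)-3-methoxyphenyl]-2-methyl-5-(trimethylsilyl)pent-3-en-1-yl]oxy}{3-methoxy-4-[(triisopropylsilyl)oxy]phenyl}methyl acetate (both acetal epimers), via diisobutylaluminium hemiacetal 14 (not isolated)
Conditions: i-Bu2AlH (DIBAL-H), CH2Cl2, −78 °C; then pyridine, DMAP, Ac2O, −78 to −20 °C; quick filtration through Et3N-deactivated silica, used at once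
Reagents that add atoms: acetic anhydride, CC(=O)OC(C)=O
Why: Reductive acetylation of an ester, in which hydride addition at −78 °C gives the tetrahedral aluminium hemiacetal 14 that is trapped on oxygen by Ac2O/DMAP before it can collapse to an aldehyde.

Step 6
Reactants: 15 the α-acetoxy ether of step 5
Product: 17 (2R,3R,4R,5S)-5-[4-(benzyloxy)-3-methoxyphenyl]-3-ethenyl-2-{3-methoxy-4-[(triisopropylsilyl)oxy]phenyl}-4-methyloxolane, via oxocarbenium acetoxytrifluoroborate 16 (not isolated)
Conditions: BF3·OEt2 (2 equiv), 2,6-di-tert-butyl-4-methylpyridine (0.5 equiv), CH2Cl2 (0.02 M), −78 °C; then Et3N, aq. NaHCO3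
Reagents that add atoms: none
Why: BF3·OEt2 removes acetate from the acetal carbon of 15 to give the aryl-stabilised (E)-oxocarbenium ion 16 (C7=O1+), the γ-carbon of the allylsilane (C8) adds to C7, and the resulting β-silyl cation loses Me3Si+ to leave a vinyl group on C8. The closest known reaction type is the intramolecular Hosomi–Sakurai (silyl-modified Sakurai) closure of 5-silylpent-3-enyl oxocarbenium ions to 3-vinyltetrahydrofurans, here with the cation generated from an ester-derived α-acetoxy ether instead of from an aldehyde. The oxolane closes by C7–C8 bond formation with the attacked C7=O1+ bond inside the new five-membered ring (endo at the electrophile) and the allylsilane C=C bond outside it (exo at the nucleophile). C7 is controlled by the (E) geometry of the cation together with an envelope in which ring A on C7' is pseudo-equatorial, which places ring B cis to ring A across O1; C8 is controlled by the C8' stereocentre, whose C–H bond eclipses the alkene (least allylic 1,3-strain) so that the future vinyl group ends trans to both the C8' methyl group and the C7 aryl group. The step needs cyclisation to outrun 2-oxonia-Cope rearrangement, protodesilylation and heterolysis of the benzylic C7'–O1 bond, and the high γ-nucleophilicity of the allylsilane, the irreversible loss of silicon, the hindered base and −78 °C should secure this.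

Step 7
Reactants: 17 the 3-vinyloxolane of step 6
Product: 19 (2R,3R,4R,5S)-5-[4-(benzyloxy)-3-methoxyphenyl]-2-{3-methoxy-4-[(triisopropylsilyl)oxy]phenyl}-4-methyloxolane-3-carbaldehyde, via secondary ozonide 18 (not isolated)
Conditions: O3, CH2Cl2, −78 °C (Sudan Red 7B end point); then PPh3, −78 °C to rt
Reagents that add atoms: ozone, [O-][O+]=O
Why: Ozonolysis (Criegee mechanism) with reductive work-up cleaves the only C=C bond, which reacts far faster than the protected arenes at −78 °C when the gas flow is stopped at the indicator end point, and leaves C8 in its already most stable arrangement.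

Step 8
Reactants: 19 the aldehyde of step 7
Product: 20 [(2R,3S,4R,5S)-5-[4-(benzyloxy)-3-methoxyphenyl]-2-{3-methoxy-4-[(triisopropylsilyl)oxy]phenyl}-4-methyloxolan-3-yl]methanol
Conditions: NaBH4, MeOH/THF, 0 °C
Reagents that add atoms: none
Why: Chemoselective borohydride reduction of the aldehyde to the primary alcohol under conditions too mild to epimerise C8.

Step 9
Reactants: 20 the primary alcohol of step 8
Product: 21 [(2R,3S,4R,5S)-5-[4-(benzyloxy)-3-methoxyphenyl]-2-{3-methoxy-4-[(triisopropylsilyl)oxy]phenyl}-4-methyloxolan-3-yl]methyl 4-methylbenzenesulfonate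
Conditions: TsCl, Et3N, DMAP (cat.), CH2Cl2, 0 °C to rt
Reagents that add atoms: 4-toluenesulfonyl chloride, Cc1ccc(cc1)S(Cl)(=O)=O
Why: Sulfonylation of the primary alcohol turns the hydroxyl group into a leaving group (tosylate formation).

Step 10
Reactants: 21 the tosylate of step 9
Product: 22 (2R,3R,4R,5S)-5-[4-(benzyloxy)-3-methoxyphenyl]-2-{3-methoxy-4-[(triisopropylsilyl)oxy]phenyl}-3,4-dimethyloxolane
Conditions: LiBHEt3, THF, 0 °C to rt
Reagents that add atoms: none
Why: SN2 displacement of the primary tosylate by hydride from LiBHEt3 gives the C8 methyl group, and aryl silyl and benzyl ethers are inert to this reagent.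

Step 11
Reactants: 22 the silyl ether of step 10
Product: 23 4-{(2R,3R,4R,5S)-5-[4-(benzyloxy)-3-methoxyphenyl]-3,4-dimethyloxolan-2-yl}-2-methoxyphenol
Conditions: Bu4NF, THF, 0 °C; aq. NH4Cl
Reagents that add atoms: none
Why: Fluoride-mediated desilylation frees the ring B phenol while the benzyl ether of ring A stays in place.

Step 12
Reactants: 23 the ring B phenol of step 11; 24 ethyl (S)-lactate
Product: 25 ethyl (2R)-2-(4-{(2R,3R,4R,5S)-5-[4-(benzyloxy)-3-methoxyphenyl]-3,4-dimethyloxolan-2-yl}-2-methoxyphenoxy)propanoate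
Conditions: 24, PPh3, DIAD, THF, 0 °C to rt
Reagents that add atoms: none
Why: Mitsunobu etherification proceeds by SN2 displacement of the activated lactate hydroxyl group by the phenoxide with inversion, so the (S)-lactate gives the (R)-configured C8'' centre.

Step 13
Reactants: 25 the aryloxy ester of step 12
Product: 26 (2R)-2-(4-{(2R,3R,4R,5S)-5-[4-(benzyloxy)-3-methoxyphenyl]-3,4-dimethyloxolan-2-yl}-2-methoxyphenoxy)propanal
Conditions: i-Bu2AlH (DIBAL-H), toluene, −78 °C; aq. KNaC4H4O6 (potassium sodium tartrate) work-up; crude used at once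
Reagents that add atoms: none
Why: Partial reduction of the ester with DIBAL-H at −78 °C stops at the aluminium hemiacetal, which releases the aldehyde on work-up, and immediate use avoids epimerisation at C8''.

Step 14
Reactants: 26 the aldehyde of step 13; 27 1-(benzyloxy)-4-bromo-2-methoxybenzene
Product: 29 (1R,2R)-1-[4-(benzyloxy)-3-methoxyphenyl]-2-(4-{(2R,3R,4R,5S)-5-[4-(benzyloxy)-3-methoxyphenyl]-3,4-dimethyloxolan-2-yl}-2-methoxyphenoxy)propan-1-ol, via arylmagnesium bromide 28 (not isolated)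
Conditions: 27, Mg, THF, rt to 40 °C; then 26, CH2Cl2, −78 °C; aq. NH4Cl
Reagents that add atoms: none
Why: Grignard addition under Cram chelation control, in which magnesium bridges the carbonyl oxygen and the α-aryloxy oxygen (helped by the ortho methoxy group) and the aryl group adds to the face opposite the C8'' methyl group, which should give the threo (7''R,8''R) alcohol.

Step 15
Reactants: 29 the bis-benzyl ether of step 14
Product: 30 (1R,2R)-1-(4-hydroxy-3-methoxyphenyl)-2-{4-[(2R,3R,4R,5S)-5-(4-hydroxy-3-methoxyphenyl)-3,4-dimethyloxolan-2-yl]-2-methoxyphenoxy}propan-1-ol (CNP0171079.2)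
Conditions: H2 (1 atm), 10% Pd/C (palladium on carbon), EtOAc, rt, stopped at full conversion
Reagents that add atoms: none
Why: Catalytic hydrogenolysis cleaves both phenolic benzyl ethers, which react much faster under neutral conditions than the benzylic alcohol and the benzylic C–O bonds of the oxolane.

**Compound list**

1 | 4-(benzyloxy)-3-methoxybenzaldehyde (O-benzylvanillin) | COc1cc(C=O)ccc1OCc1ccccc1 | starting material
2 | cis-2-butene | C/C=C\C | starting material
3 | (Z)-crotylpotassium (not isolated) | C/C=C\[CH2-].[K+] | intermediate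
4 | potassium (Z)-but-2-enyl(methoxy)bis[(−)-isopinocampheyl]borate (not isolated) | C/C=C\C[B-](OC)([C@@H]1C[C@@H]2C[C@H]([C@H]1C)C2(C)C)[C@@H]1C[C@@H]2C[C@H]([C@H]1C)C2(C)C.[K+] | intermediate
5 | B-[(Z)-but-2-enyl]bis[(−)-isopinocampheyl]borane (not isolated) | C/C=C\CB([C@@H]1C[C@@H]2C[C@H]([C@H]1C)C2(C)C)[C@@H]1C[C@@H]2C[C@H]([C@H]1C)C2(C)C | intermediate
6 | bis[(−)-isopinocampheyl]borinate of alcohol 7 (not isolated) | B(O[C@H](c1ccc(OCc2ccccc2)c(OC)c1)[C@H](C)C=C)([C@@H]1C[C@@H]2C[C@H]([C@H]1C)C2(C)C)[C@@H]1C[C@@H]2C[C@H]([C@H]1C)C2(C)C | intermediate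
7 | (1S,2R)-1-[4-(benzyloxy)-3-methoxyphenyl]-2-methylbut-3-en-1-ol (syn) | O[C@H](c1ccc(OCc2ccccc2)c(OC)c1)[C@H](C)C=C | intermediate
8 | allyltrimethylsilane | C=CC[Si](C)(C)C | starting material
9 | (1S,2R,3E)-1-[4-(benzyloxy)-3-methoxyphenyl]-2-methyl-5-(trimethylsilyl)pent-3-en-1-ol | O[C@H](c1ccc(OCc2ccccc2)c(OC)c1)[C@H](C)/C=C/C[Si](C)(C)C | intermediate
10 | vanillic acid | COc1cc(C(=O)O)ccc1O | starting material
11 | triisopropylsilyl 3-methoxy-4-[(triisopropylsilyl)oxy]benzoate (not isolated) | COc1cc(C(=O)O[Si](C(C)C)(C(C)C)C(C)C)ccc1O[Si](C(C)C)(C(C)C)C(C)C | intermediate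
12 | 3-methoxy-4-[(triisopropylsilyl)oxy]benzoic acid | COc1cc(C(=O)O)ccc1O[Si](C(C)C)(C(C)C)C(C)C | intermediate
13 | (1S,2R,3E)-1-[4-(benzyloxy)-3-methoxyphenyl]-2-methyl-5-(trimethylsilyl)pent-3-en-1-yl 3-methoxy-4-[(triisopropylsilyl)oxy]benzoate | COc1cc(C(=O)O[C@H](c2ccc(OCc3ccccc3)c(OC)c2)[C@H](C)/C=C/C[Si](C)(C)C)ccc1O[Si](C(C)C)(C(C)C)C(C)C | intermediate
14 | diisobutylaluminium hemiacetal of ester 13, epimers at the acetal carbon (not isolated) | COc1cc(C(O[Al](CC(C)C)CC(C)C)O[C@H](c2ccc(OCc3ccccc3)c(OC)c2)[C@H](C)/C=C/C[Si](C)(C)C)ccc1O[Si](C(C)C)(C(C)C)C(C)C | intermediate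
15 | α-acetoxy ether of ester 13, both epimers at the acetal carbon | COc1cc(C(OC(C)=O)O[C@H](c2ccc(OCc3ccccc3)c(OC)c2)[C@H](C)/C=C/C[Si](C)(C)C)ccc1O[Si](C(C)C)(C(C)C)C(C)C | intermediate
16 | (E)-oxocarbenium ion (C7=O1+) as its acetoxytrifluoroborate (not isolated) | COc1cc(/C=[O+]/[C@H](c2ccc(OCc3ccccc3)c(OC)c2)[C@H](C)/C=C/C[Si](C)(C)C)ccc1O[Si](C(C)C)(C(C)C)C(C)C.CC(=O)O[B-](F)(F)F | intermediate
17 | (2R,3R,4R,5S)-5-[4-(benzyloxy)-3-methoxyphenyl]-3-ethenyl-2-{3-methoxy-4-[(triisopropylsilyl)oxy]phenyl}-4-methyloxolane | COc1cc([C@@H]2O[C@H](c3ccc(OCc4ccccc4)c(OC)c3)[C@H](C)[C@H]2C=C)ccc1O[Si](C(C)C)(C(C)C)C(C)C | intermediate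
18 | 1,2,4-trioxolane (secondary ozonide) of 17, epimers at the trioxolane carbon (not isolated) | COc1cc([C@@H]2O[C@H](c3ccc(OCc4ccccc4)c(OC)c3)[C@H](C)[C@H]2C5OOCO5)ccc1O[Si](C(C)C)(C(C)C)C(C)C | intermediate
19 | (2R,3R,4R,5S)-5-[4-(benzyloxy)-3-methoxyphenyl]-2-{3-methoxy-4-[(triisopropylsilyl)oxy]phenyl}-4-methyloxolane-3-carbaldehyde | COc1cc([C@@H]2O[C@H](c3ccc(OCc4ccccc4)c(OC)c3)[C@H](C)[C@H]2C=O)ccc1O[Si](C(C)C)(C(C)C)C(C)C | intermediate
20 | [(2R,3S,4R,5S)-5-[4-(benzyloxy)-3-methoxyphenyl]-2-{3-methoxy-4-[(triisopropylsilyl)oxy]phenyl}-4-methyloxolan-3-yl]methanol | COc1cc([C@@H]2O[C@H](c3ccc(OCc4ccccc4)c(OC)c3)[C@H](C)[C@H]2CO)ccc1O[Si](C(C)C)(C(C)C)C(C)C | intermediate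
21 | 4-methylbenzenesulfonate of alcohol 20 | COc1cc([C@@H]2O[C@H](c3ccc(OCc4ccccc4)c(OC)c3)[C@H](C)[C@H]2COS(=O)(=O)c5ccc(C)cc5)ccc1O[Si](C(C)C)(C(C)C)C(C)C | intermediate
22 | (2R,3R,4R,5S)-5-[4-(benzyloxy)-3-methoxyphenyl]-2-{3-methoxy-4-[(triisopropylsilyl)oxy]phenyl}-3,4-dimethyloxolane | COc1cc([C@@H]2O[C@H](c3ccc(OCc4ccccc4)c(OC)c3)[C@H](C)[C@H]2C)ccc1O[Si](C(C)C)(C(C)C)C(C)C | intermediate
23 | 4-{(2R,3R,4R,5S)-5-[4-(benzyloxy)-3-methoxyphenyl]-3,4-dimethyloxolan-2-yl}-2-methoxyphenol | COc1cc([C@@H]2O[C@H](c3ccc(OCc4ccccc4)c(OC)c3)[C@H](C)[C@H]2C)ccc1O | intermediate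
24 | ethyl (S)-lactate | CCOC(=O)[C@H](C)O | starting material
25 | ethyl (2R)-2-(4-{(2R,3R,4R,5S)-5-[4-(benzyloxy)-3-methoxyphenyl]-3,4-dimethyloxolan-2-yl}-2-methoxyphenoxy)propanoate | CCOC(=O)[C@@H](C)Oc1ccc([C@@H]2O[C@H](c3ccc(OCc4ccccc4)c(OC)c3)[C@H](C)[C@H]2C)cc1OC | intermediate
26 | (2R)-2-(4-{(2R,3R,4R,5S)-5-[4-(benzyloxy)-3-methoxyphenyl]-3,4-dimethyloxolan-2-yl}-2-methoxyphenoxy)propanal | O=C[C@@H](C)Oc1ccc([C@@H]2O[C@H](c3ccc(OCc4ccccc4)c(OC)c3)[C@H](C)[C@H]2C)cc1OC | intermediate
27 | 1-(benzyloxy)-4-bromo-2-methoxybenzene | COc1cc(Br)ccc1OCc1ccccc1 | starting material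
28 | [4-(benzyloxy)-3-methoxyphenyl]magnesium bromide (not isolated) | COc1cc([Mg]Br)ccc1OCc1ccccc1 | intermediate
29 | (1R,2R)-1-[4-(benzyloxy)-3-methoxyphenyl]-2-(4-{(2R,3R,4R,5S)-5-[4-(benzyloxy)-3-methoxyphenyl]-3,4-dimethyloxolan-2-yl}-2-methoxyphenoxy)propan-1-ol | COc1cc([C@@H](O)[C@@H](C)Oc2ccc([C@@H]3O[C@H](c4ccc(OCc5ccccc5)c(OC)c4)[C@H](C)[C@H]3C)cc2OC)ccc1OCc1ccccc1 | intermediate
30 | (1R,2R)-1-(4-hydroxy-3-methoxyphenyl)-2-{4-[(2R,3R,4R,5S)-5-(4-hydroxy-3-methoxyphenyl)-3,4-dimethyloxolan-2-yl]-2-methoxyphenoxy}propan-1-ol (CNP0171079.2) | COc1cc([C@@H](O)[C@@H](C)Oc2ccc([C@@H]3O[C@H](c4ccc(O)c(OC)c4)[C@H](C)[C@H]3C)cc2OC)ccc1O | target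

**Step count and risks**

Total step count: 15. Longest linear sequence: 14 steps (steps 1, 2 and 4 to 15, from compound 1); step 3 is a one-step side branch.

Steps most likely to fail:

1. Step 6. The process at risk is facial selection at the alkene carbon: a synclinal approach of the allylsilane would form C8 with the vinyl group cis to the C8' methyl and the C7 aryl group. The fallback replaces kinetic control of C8 by thermodynamic control at the aldehyde stage. It sets out from 15: the cyclisation is run as in step 6 and would then give the all-cis 3-vinyloxolane F1, which is the C8 epimer of 17, alone or mixed with 17. F1 is ozonised as in step 7 (O3, CH2Cl2, −78 °C; then PPh3) through its secondary ozonide F2 to the C8-epimeric aldehyde F3, whose formyl group is cis to both ring neighbours. Treatment of F3 with DBU in CH2Cl2 at room temperature should epimerise the α-carbon by enolisation to the arrangement trans to both neighbours. Ring opening by β-elimination is the reverse of a 5-endo-trig closure and is stereoelectronically slow. This gives 19, where the fallback rejoins the route.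

2. Step 5. The process at risk is collapse of the aluminium hemiacetal of the electron-rich aryl ester before acetylation (over-reduction), or ionisation and hydrolysis of the very labile benzylic acetoxy acetal during handling. The fallback makes the same cation without the ester. It sets out from 9. Vanillin F4 is silylated (i-Pr3SiCl, imidazole, DMF, rt) to 3-methoxy-4-[(triisopropylsilyl)oxy]benzaldehyde F5, and 9 is silylated (Me3SiCl, Et3N, CH2Cl2, 0 °C) to its trimethylsilyl ether F6. F5 and F6 are combined with Me3SiOTf (0.2 equiv) in CH2Cl2 at −78 °C (silyl-modified Sakurai condensation): the silyl ether and the aldehyde give the oxocarbenium ion of 16 directly, and it closes as in step 6. The fallback rejoins the route at 17.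

3. Step 14. The process at risk is weak chelation by the aryl ether oxygen, so that addition follows the Felkin–Anh course and the erythro alcohol forms; enolisation of the α-aryloxy aldehyde is a lesser risk. The fallback inverts the carbinol centre instead of relying on the addition. It sets out from 26 and 28: the addition is run as in step 14 and the erythro alcohol F7, the (7''S,8''R) epimer of 29, is separated by chromatography. A Mitsunobu reaction of F7 with 4-nitrobenzoic acid (PPh3, DIAD, THF, 0 °C) inverts C7'' and gives the threo 4-nitrobenzoate F8. Methanolysis of F8 (K2CO3, MeOH, rt) returns 29, where the fallback rejoins the route.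

Further compounds
F1 | step 6 | (2R,3S,4R,5S)-5-[4-(benzyloxy)-3-methoxyphenyl]-3-ethenyl-2-{3-methoxy-4-[(triisopropylsilyl)oxy]phenyl}-4-methyloxolane (C8 epimer of 17) | COc1cc([C@@H]2O[C@H](c3ccc(OCc4ccccc4)c(OC)c3)[C@H](C)[C@@H]2C=C)ccc1O[Si](C(C)C)(C(C)C)C(C)C
F2 | step 6 | secondary ozonide of F1 | COc1cc([C@@H]2O[C@H](c3ccc(OCc4ccccc4)c(OC)c3)[C@H](C)[C@@H]2C5OOCO5)ccc1O[Si](C(C)C)(C(C)C)C(C)C
F3 | step 6 | C8 epimer of aldehyde 19 | COc1cc([C@@H]2O[C@H](c3ccc(OCc4ccccc4)c(OC)c3)[C@H](C)[C@@H]2C=O)ccc1O[Si](C(C)C)(C(C)C)C(C)C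
F4 | step 5 | vanillin | COc1cc(C=O)ccc1O
F5 | step 5 | 3-methoxy-4-[(triisopropylsilyl)oxy]benzaldehyde | COc1cc(C=O)ccc1O[Si](C(C)C)(C(C)C)C(C)C
F6 | step 5 | trimethylsilyl ether of 9 | C[Si](C)(C)O[C@H](c1ccc(OCc2ccccc2)c(OC)c1)[C@H](C)/C=C/C[Si](C)(C)C
F7 | step 14 | (1S,2R) erythro epimer of 29 at C7'' | COc1cc([C@H](O)[C@@H](C)Oc2ccc([C@@H]3O[C@H](c4ccc(OCc5ccccc5)c(OC)c4)[C@H](C)[C@H]3C)cc2OC)ccc1OCc1ccccc1
F8 | step 14 | 4-nitrobenzoate of 29 | COc1cc([C@@H](OC(=O)c2ccc([N+](=O)[O-])cc2)[C@@H](C)Oc2ccc([C@@H]3O[C@H](c4ccc(OCc5ccccc5)c(OC)c4)[C@H](C)[C@H]3C)cc2OC)ccc1OCc1ccccc1
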